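**Plan**
1. Cuts: the C15–O(acyl) ester bond comes off first. The C2 carbinol goes back to the C2 ketone and its ethyl enol ether. C3–C4 and C5–C10 are then cut together, which opens rings A and B at once to an acyclic tetraene. In the chain the cuts are C1–C2 (Stille), C10–C20 and C10≡C1 (methylalumination, alkyne homologation), C9–C10 ([2,3]-Wittig–Still) and C6–C7 (allylation).
2. Enabling feature: ring A (C1–C5, C10) is a cyclohexane whose only heteroatom sits on C2, "para" to C5. It is therefore the reduced adduct of the 2-ethoxydiene C3=C2(OEt)–C1=C10 and the alkene C4=C5. The other four atoms of ring B, C6–C7=C8–C9 with their cis double bond, form a ready-made tether between C5 and C10.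
3. Forward: (S)-citronellol supplies C7–C9 and C11–C17. Allylation and cross metathesis add C4–C6, C18 and C19. The [2,3]-shift adds C10, the alkyne and methylalumination add C1 and C20, and the Stille coupling adds C2–C3. Both rings then close in one operation, and ketone reduction, desilylation and esterification finish the route.
4. Stereochemistry: C13 comes from (S)-citronellol. A temporary C7 carbinol from (S)-BINOL/Ti allylation is passed suprafacially to C9 and erased, which also fixes the 7Z alkene. C9 directs C10 and C5 in the cycloaddition. C2 is set by thermodynamically controlled ketone reduction, and the Z-cinnamate by Still–Gennari olefination.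

Key step: step 11

Remark: labdane numbering is used throughout (C1–C10 decalin, C11–C16 side chain, C17 on C8, C18/C19 on C4, C20 on C10). The free phenol of 20 is assumed to need no protection in the final Mitsunobu esterification, since the carboxylic acid is far more acidic.

**Step 1**
Reactants: 1 (S)-(−)-citronellol
Product: 2 tert-butyl{[(3S)-3,7-dimethyloct-6-en-1-yl]oxy}diphenylsilane
Conditions: TBDPSCl, imidazole, DMF, 0 °C → rt
Reagents that add atoms: tert-butyl(chloro)diphenylsilane, CC(C)(C)[Si](Cl)(c1ccccc1)c1ccccc1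
Why: Standard silylation of a primary alcohol gives an ether that should survive base, organometallics, mild acid and SmI2, and C13 is taken unchanged from the chiral pool.

**Step 2**
Reactants: 2 tert-butyl{[(3S)-3,7-dimethyloct-6-en-1-yl]oxy}diphenylsilane
Product: 3 (2E,6S)-8-(tert-butyldiphenylsilyloxy)-2,6-dimethyloct-2-enal
Conditions: SeO2 (1.2 equiv), 1,4-dioxane, 80 °C
Reagents that add atoms: selenium dioxide, O=[Se]=O
Why: Riley allylic oxidation (ene reaction, then [2,3]-shift) attacks the methyl group trans to the chain of a trisubstituted alkene, so the (E)-enal should form.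

**Step 3**
Reactants: 3 (2E,6S)-8-(tert-butyldiphenylsilyloxy)-2,6-dimethyloct-2-enal
Product: 4 (4S,5E,9S)-11-(tert-butyldiphenylsilyloxy)-5,9-dimethylundeca-1,5-dien-4-ol
Conditions: allylSnBu3, (S)-BINOL (20 mol %), Ti(OiPr)4 (10 mol %), 4 Å MS, CH2Cl2, −20 °C; aq NaHCO3
Reagents that add atoms: allyltributylstannane, C=CC[Sn](CCCC)(CCCC)CCCC
Why: In the Keck asymmetric allylation the (S)-BINOL–titanium complex directs the stannane to one face of α-methyl enals, so the temporary (S)-carbinol at C7 should form under catalyst control without influence from remote C13.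

**Step 4**
Reactants: 4 (4S,5E,9S)-11-(tert-butyldiphenylsilyloxy)-5,9-dimethylundeca-1,5-dien-4-ol
Product: 5 (5S,6E,10S)-12-(tert-butyldiphenylsilyloxy)-2,6,10-trimethyldodeca-2,6-dien-5-ol
Conditions: Grubbs II (3 mol %), 2-methylbut-2-ene (solvent), 40 °C
Reagents that add atoms: 2-methylbut-2-ene, CC=C(C)C
Why: Olefin cross metathesis with 2-methylbut-2-ene turns a terminal vinyl group into a prenyl group, and the trisubstituted C8=C9 alkene is too hindered to take part.

**Step 5**
Reactants: 5 (5S,6E,10S)-12-(tert-butyldiphenylsilyloxy)-2,6,10-trimethyldodeca-2,6-dien-5-ol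
Product: 6 tributylstannylmethyl ether of 5
Conditions: KH, Bu3SnCH2I, THF, 0 °C → rt
Reagents that add atoms: tributyl(iodomethyl)stannane, CCCC[Sn](CI)(CCCC)CCCC
Why: Williamson etherification of the potassium alkoxide with the primary iodide leaves the C7 configuration untouched.

**Step 6**
Reactants: 6 tributylstannylmethyl ether of 5
Product: 8 (2S,3Z)-2-[(3S)-5-(tert-butyldiphenylsilyloxy)-3-methylpentyl]-3,7-dimethylocta-3,6-dien-1-ol, via lithiomethyl ether 7 (not isolated)
Conditions: n-BuLi, THF, −78 °C; H2O
Reagents that add atoms: none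
Why: Tin–lithium exchange starts the suprafacial [2,3]-Wittig–Still shift, whose envelope with the C7 substituent pseudoaxial (avoiding A(1,2) strain with the C8 methyl group) should give the Z-trisubstituted C7=C8 alkene and pass the (S)-C7 configuration to C9.

**Step 7**
Reactants: 8 (2S,3Z)-2-[(3S)-5-(tert-butyldiphenylsilyloxy)-3-methylpentyl]-3,7-dimethylocta-3,6-dien-1-ol
Product: 9 (2S,3Z)-2-[(3S)-5-(tert-butyldiphenylsilyloxy)-3-methylpentyl]-3,7-dimethylocta-3,6-dienal
Conditions: Dess–Martin periodinane, CH2Cl2, 0 °C → rt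
Reagents that add atoms: none
Why: Dess–Martin oxidation is fast and nearly neutral, so the α-stereocentre C9 and the β,γ-alkene should stay in place if 9 is used at once.

**Step 8**
Reactants: 9 (2S,3Z)-2-[(3S)-5-(tert-butyldiphenylsilyloxy)-3-methylpentyl]-3,7-dimethylocta-3,6-dienal
Product: 10 (3R,4Z)-3-[(3S)-5-(tert-butyldiphenylsilyloxy)-3-methylpentyl]-4,8-dimethylnona-4,7-dien-1-yne
Conditions: dimethyl (1-diazo-2-oxopropyl)phosphonate, K2CO3, MeOH, 0 °C
Reagents that add atoms: Ohira–Bestmann reagent, COP(=O)(OC)C(=[N+]=[N-])C(C)=O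
Why: The Ohira–Bestmann variant of the Seyferth–Gilbert homologation converts the aldehyde into the terminal alkyne C10≡C1 under mild base, and the CIP descriptor at C9 changes only because the priorities change.

**Step 9**
Reactants: 10 (3R,4Z)-3-[(3S)-5-(tert-butyldiphenylsilyloxy)-3-methylpentyl]-4,8-dimethylnona-4,7-dien-1-yne
Product: 12 (1E,3S,4Z)-1-iodo-2,4,8-trimethyl-3-[(3S)-5-(tert-butyldiphenylsilyloxy)-3-methylpentyl]nona-1,4,7-triene, via alkenylalane 11 (not isolated)
Conditions: Me3Al, Cp2ZrCl2 (25 mol %), CH2Cl2, 0 °C → rt; I2, THF, −30 °C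
Reagents that add atoms: trimethylaluminium, C[Al](C)C; iodine, II
Why: Negishi zirconium-catalysed methylalumination adds CH3 (C20) and Al syn across the terminal alkyne with the methyl group on the inner carbon, and iodinolysis with retention should give the (E)-iodide while the trisubstituted alkenes stay inert.

**Step 10**
Reactants: 12 (1E,3S,4Z)-1-iodo-2,4,8-trimethyl-3-[(3S)-5-(tert-butyldiphenylsilyloxy)-3-methylpentyl]nona-1,4,7-triene
Product: 13 (3E,5S,6Z)-2-ethoxy-4,6,10-trimethyl-5-[(3S)-5-(tert-butyldiphenylsilyloxy)-3-methylpentyl]undeca-1,3,6,9-tetraene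
Conditions: tributyl(1-ethoxyvinyl)stannane, Pd2(dba)3 (2.5 mol %), AsPh3 (10 mol %), NMP, 40 °C; Et3N-deactivated silica
Reagents that add atoms: tributyl(1-ethoxyvinyl)stannane, CCOC(=C)[Sn](CCCC)(CCCC)CCCC
Why: Stille coupling proceeds with retention of the alkene geometry under neutral conditions and installs the 2-ethoxydiene without any enolisation that could touch the doubly allylic C9–H.

**Step 11**
Reactants: 13 (3E,5S,6Z)-2-ethoxy-4,6,10-trimethyl-5-[(3S)-5-(tert-butyldiphenylsilyloxy)-3-methylpentyl]undeca-1,3,6,9-tetraene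
Product: 15 (13S)-15-(tert-butyldiphenylsilyloxy)labd-7-en-2-one, via enol ether 14 (not isolated)
Conditions: (4-BrC6H4)3N•+ SbCl6− (10 mol %), 2,6-di-tert-butylpyridine (30 mol %), CH2Cl2 (5 mM), −30 → 0 °C, Ar, dark; then 1 M aq HCl, THF, 0 °C
Reagents that add atoms: water, O
Why: Proposed new method: the aminium salt removes one electron from the 2-ethoxydiene C3=C2(OEt)–C1=C10, the only π system of 13 within its reach, and the radical cation, a vinylogous oxocarbenium ion electrophilic at C10, is attacked by C5 of the prenyl alkene in the Markovnikov sense; the distonic ion so formed (tertiary cation at C4, 2-ethoxyallyl radical C1–C2–C3) closes C3–C4, and the enol-ether radical cation of 14 takes an electron from the next molecule of 13, so that the net result is a hole-catalysed [4+2] cycloaddition that does not depend on the frontier-orbital gap or on unhindered termini, as a thermal reaction of this electron-rich, doubly quaternising pair would. The closest known reaction types are the aminium-salt- or photoredox-induced radical-cation Diels–Alder reaction, known also intramolecularly and with fully substituted alkene termini, and the oxidative coupling of enol-ether radical cations with trisubstituted alkenes that builds quaternary carbons; new here is that the ionised partner is a 2-alkoxydiene and the 2π partner an isolated trialkyl alkene. Ring B (C5–C10) closes through the C5–C10 bond, a 6-exo attack on the alkene held in reach by the four-atom tether C6–C7=C8–C9 with its Z double bond, and ring A (C1–C5, C10) through the C3–C4 bond, a 6-endo closure onto the allyl terminus, which together amount to a type-1 intramolecular Diels–Alder reaction giving a fused decalin. C10 is set by C9, because allylic strain keeps C9–H in the diene plane next to C1–H, the tether reaches one diene face and the C11 chain stands anti to the incoming alkene, which places C20 and C11 cis as in the target; C5 is set by the exo, half-chair arrangement of the tether, which keeps C6 away from the diene and puts H5 trans to C20 (trans-decalin). The step needs chemoselective oxidation (secured by the large gap in oxidation potential between the alkoxydiene and the trialkyl alkenes), regioselectivity (enforced by the tether and matched by cation stability at C4 and C2) and absence of acid (secured by the hindered pyridine, which removes protons but should not intercept the ions). Mild aqueous acid then hydrolyses enol ether 14 to ketone 15 and so removes the ethyl helper.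

**Step 12**
Reactants: 15 (13S)-15-(tert-butyldiphenylsilyloxy)labd-7-en-2-one
Product: 16 (13S)-15-(tert-butyldiphenylsilyloxy)labd-7-en-2α-ol
Conditions: SmI2 (4 equiv), H2O, THF, rt
Reagents that add atoms: none
Why: Single-electron (ketyl) reduction with SmI2–H2O should give the thermodynamic equatorial 2α-alcohol, because the axial 2β-epimer would suffer two syn-axial contacts with C20 and the 4β-methyl group (the same contacts make hydride reagents deliver the wrong epimer), and isolated alkenes are inert.

**Step 13**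
Reactants: 16 (13S)-15-(tert-butyldiphenylsilyloxy)labd-7-en-2α-ol
Product: 17 (13S)-labd-7-ene-2α,15-diol
Conditions: TBAF, THF, rt; H2O
Reagents that add atoms: none
Why: Fluoride-induced desilylation frees the primary C15 alcohol and touches nothing else.

**Step 14**
Reactants: 18 4-(tert-butyldimethylsilyloxy)benzaldehyde
Product: 19 methyl (Z)-3-[4-(tert-butyldimethylsilyloxy)phenyl]prop-2-enoate
Conditions: (CF3CH2O)2P(O)CH2CO2Me, KHMDS, 18-crown-6, THF, −78 °C
Reagents that add atoms: methyl bis(2,2,2-trifluoroethyl)phosphonoacetate, COC(=O)CP(=O)(OCC(F)(F)F)OCC(F)(F)F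
Why: In Still–Gennari olefination the electron-poor phosphonate eliminates fast and irreversibly from the kinetic adduct, so aromatic aldehydes should give the (Z)-cinnamate.

**Step 15**
Reactants: 19 methyl (Z)-3-[4-(tert-butyldimethylsilyloxy)phenyl]prop-2-enoate
Product: 20 (Z)-4-hydroxycinnamic acid
Conditions: LiOH, THF–MeOH–H2O, rt, dark; 1 M HCl, 0 °C
Reagents that add atoms: lithium hydroxide, [Li+].[OH-]
Why: Saponification cleaves the methyl ester and the base-labile phenolic silyl ether in one operation, and exclusion of light should keep the Z geometry.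

**Step 16**
Reactants: 17 (13S)-labd-7-ene-2α,15-diol; 20 (Z)-4-hydroxycinnamic acid
Product: 21 (13S)-2α-hydroxylabd-7-en-15-yl (Z)-4-hydroxycinnamate (target)
Conditions: PPh3, DIAD (1.1 equiv each, betaine pre-formed), THF, −10 → 0 °C, dark
Reagents that add atoms: none
Why: Mitsunobu esterification activates the primary C15 alcohol well ahead of the secondary C2 alcohol and uses the carboxylate (not the phenol) as nucleophile, so the acid is never activated as an acyl donor and its Z alkene should be kept.

**Compound list**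
1 | (S)-(−)-citronellol, (3S)-3,7-dimethyloct-6-en-1-ol | CC(C)=CCC[C@H](C)CCO | starting material
2 | tert-butyl{[(3S)-3,7-dimethyloct-6-en-1-yl]oxy}diphenylsilane | CC(C)=CCC[C@H](C)CCO[Si](c1ccccc1)(c1ccccc1)C(C)(C)C | intermediate
3 | (2E,6S)-8-(tert-butyldiphenylsilyloxy)-2,6-dimethyloct-2-enal | O=C/C(C)=C/CC[C@H](C)CCO[Si](c1ccccc1)(c1ccccc1)C(C)(C)C | intermediate
4 | (4S,5E,9S)-11-(tert-butyldiphenylsilyloxy)-5,9-dimethylundeca-1,5-dien-4-ol | C=CC[C@H](O)/C(C)=C/CC[C@H](C)CCO[Si](c1ccccc1)(c1ccccc1)C(C)(C)C | intermediate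
5 | (5S,6E,10S)-12-(tert-butyldiphenylsilyloxy)-2,6,10-trimethyldodeca-2,6-dien-5-ol | CC(C)=CC[C@H](O)/C(C)=C/CC[C@H](C)CCO[Si](c1ccccc1)(c1ccccc1)C(C)(C)C | intermediate
6 | tributylstannylmethyl ether of 5 | CC(C)=CC[C@H](OC[Sn](CCCC)(CCCC)CCCC)/C(C)=C/CC[C@H](C)CCO[Si](c1ccccc1)(c1ccccc1)C(C)(C)C | intermediate
7 | lithiomethyl ether of 5 | CC(C)=CC[C@H](OC[Li])/C(C)=C/CC[C@H](C)CCO[Si](c1ccccc1)(c1ccccc1)C(C)(C)C | intermediate
8 | (2S,3Z)-2-[(3S)-5-(tert-butyldiphenylsilyloxy)-3-methylpentyl]-3,7-dimethylocta-3,6-dien-1-ol | CC(C)=CC/C=C(/C)[C@@H](CO)CC[C@H](C)CCO[Si](c1ccccc1)(c1ccccc1)C(C)(C)C | intermediate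
9 | (2S,3Z)-2-[(3S)-5-(tert-butyldiphenylsilyloxy)-3-methylpentyl]-3,7-dimethylocta-3,6-dienal | CC(C)=CC/C=C(/C)[C@@H](C=O)CC[C@H](C)CCO[Si](c1ccccc1)(c1ccccc1)C(C)(C)C | intermediate
10 | (3R,4Z)-3-[(3S)-5-(tert-butyldiphenylsilyloxy)-3-methylpentyl]-4,8-dimethylnona-4,7-dien-1-yne | CC(C)=CC/C=C(/C)[C@@H](C#C)CC[C@H](C)CCO[Si](c1ccccc1)(c1ccccc1)C(C)(C)C | intermediate
11 | (E)-alkenyl(dimethyl)alane from methylalumination of 10 | CC(C)=CC/C=C(/C)[C@@H](/C(C)=C/[Al](C)C)CC[C@H](C)CCO[Si](c1ccccc1)(c1ccccc1)C(C)(C)C | intermediate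
12 | (1E,3S,4Z)-1-iodo-2,4,8-trimethyl-3-[(3S)-5-(tert-butyldiphenylsilyloxy)-3-methylpentyl]nona-1,4,7-triene | CC(C)=CC/C=C(/C)[C@@H](/C(C)=C/I)CC[C@H](C)CCO[Si](c1ccccc1)(c1ccccc1)C(C)(C)C | intermediate
13 | (3E,5S,6Z)-2-ethoxy-4,6,10-trimethyl-5-[(3S)-5-(tert-butyldiphenylsilyloxy)-3-methylpentyl]undeca-1,3,6,9-tetraene | CC(C)=CC/C=C(/C)[C@@H](/C(C)=C/C(=C)OCC)CC[C@H](C)CCO[Si](c1ccccc1)(c1ccccc1)C(C)(C)C | intermediate
14 | (13S)-2-ethoxy-15-(tert-butyldiphenylsilyloxy)labda-1,7-diene (5α-H, 9α-H, 10β-CH3) | CC1=CC[C@H]2C(C)(C)CC(OCC)=C[C@]2(C)[C@H]1CC[C@H](C)CCO[Si](c1ccccc1)(c1ccccc1)C(C)(C)C | intermediate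
15 | (13S)-15-(tert-butyldiphenylsilyloxy)labd-7-en-2-one | CC1=CC[C@H]2C(C)(C)CC(=O)C[C@]2(C)[C@H]1CC[C@H](C)CCO[Si](c1ccccc1)(c1ccccc1)C(C)(C)C | intermediate
16 | (13S)-15-(tert-butyldiphenylsilyloxy)labd-7-en-2α-ol | CC1=CC[C@H]2C(C)(C)C[C@H](O)C[C@]2(C)[C@H]1CC[C@H](C)CCO[Si](c1ccccc1)(c1ccccc1)C(C)(C)C | intermediate
17 | (13S)-labd-7-ene-2α,15-diol | CC1=CC[C@H]2C(C)(C)C[C@H](O)C[C@]2(C)[C@H]1CC[C@H](C)CCO | intermediate
18 | 4-(tert-butyldimethylsilyloxy)benzaldehyde | O=Cc1ccc(O[Si](C)(C)C(C)(C)C)cc1 | starting material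
19 | methyl (Z)-3-[4-(tert-butyldimethylsilyloxy)phenyl]prop-2-enoate | COC(=O)/C=C\c1ccc(O[Si](C)(C)C(C)(C)C)cc1 | intermediate
20 | (Z)-4-hydroxycinnamic acid | OC(=O)/C=C\c1ccc(O)cc1 | intermediate
21 | (2S,5S,9S,10S,13S)-2-hydroxylabd-7-en-15-yl (Z)-4-hydroxycinnamate | CC1=CC[C@H]2C(C)(C)C[C@H](O)C[C@]2(C)[C@H]1CC[C@H](C)CCOC(=O)/C=C\c1ccc(O)cc1 | target

Total step count: 16. Longest linear sequence: 14 (steps 1–13 and 16).

**Steps most likely to fail**

1. Step 11 (Proposed new method).
   - What may go wrong: the radical cation may lose the doubly allylic C9 proton; the C4 cation may lose a proton before ring A closes; the enol ether product may be over-oxidised; weak exo/endo control may lead to a cis ring fusion.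
   - Fallback: a stepwise polar annulation by known chemistry, from 13 back to 15.
   - Mild acid hydrolysis of 13 gives the (E)-methyl enone F1.
   - MeAlCl2 in CH2Cl2 induces the intramolecular conjugate addition of the prenyl alkene to the enone. This forms C5–C10 through a chair-like array, ends by proton transfer from a C4 methyl group as a formal ene reaction, and gives the monocyclic isopropenyl ketone F2.
   - Cobalt-catalysed Markovnikov hydrochlorination (TsCl, PhSiH3, EtOH) of the 1,1-disubstituted alkene, which reacts ahead of the trisubstituted one, gives the tertiary chloride F3.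
   - LDA/TMSCl at −78 °C gives the kinetic trimethylsilyl enol ether F4.
   - TiCl4 in CH2Cl2 then closes C3–C4 by Lewis-acid-mediated α-tert-alkylation of the silyl enol ether and delivers 15.

2. Step 8.
   - What may go wrong: enolisation of aldehyde 9 in basic methanol, with epimerisation at C9 or migration of the C7=C8 bond into conjugation.
   - Fallback: a base-free Wittig-type homologation, from 9 back to 10.
   - Corey–Fuchs reaction with CBr4/PPh3 in CH2Cl2 at 0 °C gives the 1,1-dibromoalkene F5.
   - n-BuLi (2 equiv) in THF at −78 °C brings about bromine–lithium exchange and rearrangement to the lithium acetylide, which is protonated to 10.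

3. Step 16.
   - What may go wrong: Z → E isomerisation of the cinnamate through reversible phosphine addition or stray light; competing O-alkylation of the phenol; partial reaction at the C2 alcohol.
   - Fallback: the Z alkene is built on the terpenoid instead of being carried in, from 17 back to 21.
   - EDC-mediated acylation of the primary alcohol of 17 with bis(2,2,2-trifluoroethyl)phosphonoacetic acid gives the phosphonoacetate F6.
   - Still–Gennari olefination of F6 (KHMDS, 18-crown-6, THF, −78 °C) with aldehyde 18 gives the O-silylated (Z)-ester F7.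
   - TBAF buffered with AcOH at 0 °C removes the phenolic silyl group to give 21.

**Further compounds**
F1 | step 11 | (3E,5S,6Z)-4,6,10-trimethyl-5-[(3S)-5-(tert-butyldiphenylsilyloxy)-3-methylpentyl]undeca-3,6,9-trien-2-one | CC(C)=CC/C=C(/C)[C@@H](/C(C)=C/C(C)=O)CC[C@H](C)CCO[Si](c1ccccc1)(c1ccccc1)C(C)(C)C
F2 | step 11 | monocyclic ketone: ring B with isopropenyl at C5 and acetonyl plus methyl at C10 (3,4-seco-labda-4(18),7-dien-2-one) | CC1=CC[C@@H](C(C)=C)[C@](C)(CC(C)=O)[C@H]1CC[C@H](C)CCO[Si](c1ccccc1)(c1ccccc1)C(C)(C)C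
F3 | step 11 | tertiary chloride from F2 (4-chloro-3,4-seco-labd-7-en-2-one) | CC1=CC[C@@H](C(C)(C)Cl)[C@](C)(CC(C)=O)[C@H]1CC[C@H](C)CCO[Si](c1ccccc1)(c1ccccc1)C(C)(C)C
F4 | step 11 | kinetic trimethylsilyl enol ether of F3 (C2=C3) | CC1=CC[C@@H](C(C)(C)Cl)[C@](C)(CC(=C)O[Si](C)(C)C)[C@H]1CC[C@H](C)CCO[Si](c1ccccc1)(c1ccccc1)C(C)(C)C
F5 | step 8 | 1,1-dibromoalkene from 9 | CC(C)=CC/C=C(/C)[C@@H](C=C(Br)Br)CC[C@H](C)CCO[Si](c1ccccc1)(c1ccccc1)C(C)(C)C
F6 | step 16 | (13S)-2α-hydroxylabd-7-en-15-yl bis(2,2,2-trifluoroethyl)phosphonoacetate | CC1=CC[C@H]2C(C)(C)C[C@H](O)C[C@]2(C)[C@H]1CC[C@H](C)CCOC(=O)CP(=O)(OCC(F)(F)F)OCC(F)(F)F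
F7 | step 16 | (13S)-2α-hydroxylabd-7-en-15-yl (Z)-4-(tert-butyldimethylsilyloxy)cinnamate | CC1=CC[C@H]2C(C)(C)C[C@H](O)C[C@]2(C)[C@H]1CC[C@H](C)CCOC(=O)/C=C\c1ccc(O[Si](C)(C)C(C)(C)C)cc1
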